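## Structural features

The target is a squalene-derived triterpenoid. A trans-fused oxepane–cyclohexane bicycle (rings A and B) is joined through the two-carbon chain C12–C13 to a tetrasubstituted cyclohexene (ring C), which carries an (E)-4-hydroxy-4-methylpent-2-enyl chain. Ring A holds O1, the gem-dimethyl carbon C2 and the secondary carbinol C3 (R). It shares the quaternary carbon C6 (methyl) and the ether methine C7 with ring B, which also carries the tertiary carbinol C10 (axial OH) and C11 with its equatorial chain. C6, C7, C10 and C11 are contiguous, and two of them are fully substituted. Ring C adds the vicinal pair C18 (carbinol) and quaternary C19, remote from the first set, so both halves must be made as single enantiomers and then joined. Fragile points are the tertiary allylic alcohol at C23 (ionization), the tertiary carbinol at C10, and, during the synthesis, a C11 centre that is α to a C10 carbonyl while it is allylic or β-oxygenated. The real difficulty is the seven-membered ether whose oxygen bridges a tertiary carbon (C2) and a ring-fusion methine (C7) next to the quaternary C6; neither C–O bond is easily made by substitution. The key step exploits the fact that O1–C2(Me)2–C3(O) with C7 on O1 is the skeleton of a 2,2-dimethylfuran-3(2H)-one. Its C4=C7 bond takes up the alkene C5=C6 to close ring B, and later cleavage of C4–C7 expands the five-membered ring to ring A with both C–O bonds already in place.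

## Logic of the disconnections

40 to 38: the C21=C22 double bond (cross-metathesis) and the two O–Si bonds are cut. The acid-sensitive tertiary allylic alcohol is thereby introduced last and the side chain is carried as a plain allyl group. The forward step must leave the tetrasubstituted C14=C15 alkene untouched and the final deprotection must be basic.

38 to 37: the C10–CH3 bond is cut. The axial tertiary carbinol becomes a ketone and one stereocentre is removed. The methyl nucleophile must add rather than enolize C11 and must enter from the equatorial side.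

37 to 26 and 34 (through 36): the sp3–sp2 bond C13–C14 is cut, the only link between the two stereochemical domains and adjacent to a carbon that can be an enol triflate. This gives two halves of similar size. The forward coupling must tolerate a triflate flanked by a quaternary centre and a borane next to the congested C11.

34 to 27: the C15 methyl, the C19 allyl group and the C18 hydride are removed to reach a symmetric dione. C18 and C19 are set together in one desymmetrizing reduction, which must select one enantiotopic carbonyl and place OH cis to allyl.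

26 to 21: C12=C13 is traced to a C12 aldehyde and then to the protected carbinol, and the C3 carbinol to a ketone. No ring bond changes. The forward steps need reagent control at C3 and must not epimerize C11 at the aldehyde stage; C10 stays a ketal throughout so that C11 is never α to a free ketone here.

21 to 19: in the retrosynthetic sense C4 and C7 are joined, so the oxepanone becomes a furanone fused to a cyclobutane. This removes the seven-membered ether problem. The forward step must break C4–C7 and no other bond, and must deliver hydrogen to C7 trans to the C6 methyl group.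

19 to 18: C4–C5 and C6–C7 are cut (key step). Two rings and three stereocentres are removed, leaving a flat furanone, a 1,1-disubstituted alkene and one stereocentre (C11). The forward step must give the straight adduct and must use C11 to choose the alkene face.

18 to 12 and 14 (through 17): O1–C7 and C3–C4 are cut, which is the standard furanone synthesis from a terminal alkyne and a 2-hydroxy-acid derivative; 14 comes from 13 in one step. The acylation must not touch the ketal and the ring closure must be mild.

12 to 7 and 8 (through 10 and 11): C9–C10 is cut (ketone synthesis from a Weinreb amide). The demand is that the β,γ-unsaturated ketone with its α-stereocentre is ketalized without enolization.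

7 to 1 and 2 (through 4 and 6): C11–C12 is cut. The only stereocentre of the photosubstrate comes from an auxiliary-controlled alkylation, which must occur at the α-carbon of the dienolate and must not move the alkene into conjugation.

## Other disconnections considered

Alternative 1: The cut is at C11–C12 and C5–C6. In the forward step the magnesium alkoxide of hydroxy enone A1 directs the ring C Grignard reagent A2 to C11, syn to the C10 oxygen, and the resulting enolate is trapped at C6 by vinyl ketone A3 to give diketone A4.
- In its favour: ring C, the linker and the quaternary C6 arrive in one operation; C10 and C11 are set by a well-understood directing effect; no separate linker steps are needed.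
- Against it here: the hindered trisubstituted enolate must add to a polymerizable vinyl ketone faster than it exchanges protons. Ring A is not closed; it still needs a reductive etherification between a tertiary oxygen and the hindered C7 ketone, with C7 and C3 set afterwards.
- Comparison: in convergence and step economy this plan is the better one, and its control of C10/C11 is at least equal. All its steps are ground-state ionic reactions, which are easier to predict than a triplet diradical. The chosen plan is stronger on the structural crux, because both C–O bonds of ring A exist before ring B is formed.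

Alternative 2: The cut is at O1–C2 and C6–C11. In the forward step a Lewis acid activates the terminal epoxide of diepoxide A5, the C6/C7 epoxide oxygen attacks C2, and the epoxonium ion is opened at C6 by enol carbon C11 to give A6.
- In its favour: rings A and B, with C3, C6 and C7, follow from two reagent-controlled epoxidations and stereospecific anti openings. A5 is a few steps from geranyl bromide and an acetoacetate. A6 already carries C3–OH and a C10 ketone.
- Against it here: attack at C2 (seven-membered ring) competes with attack at C3 (six-membered ring) and with early capture of either cation; O-alkylation of the keto ester competes with C-alkylation. C12 must still be reduced and linked.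
- Comparison: it is equal or better in step economy and clearly better in the certainty of the ring-fusion stereochemistry, which follows from the E alkene. The chosen plan is better in constitutional certainty (the seven-membered ring cannot be replaced by a six-membered one) and weaker in facial control, which rests on one stereocentre.

Alternative 3: The cut is at O1–C7. In the forward step a peracid converts trans-decalone A7 to lactone A8; the more substituted C7 migrates with retention.
- In its favour: the trans fusion and the quaternary C6 come from established decalone chemistry, and migratory aptitude and retention make this the most reliable key step of the four.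
- Against it here: A8 lacks the C2 methyl groups and the C3 oxygen. Turning a lactone carbonyl into a gem-dimethyl ether carbon needs ring opening and re-closure at a tertiary centre or a multistep methylenation sequence, and C10/C11 functionality is still missing, so the route is the longest.
- Comparison: it is better in reliability of the key step and of the C6/C7 relationship. It is worse in step economy and in how much of ring A the key step delivers; the chosen plan installs C2, the C3 oxygen and both C–O bonds at once.

Key step: step 10

Assumption: atoms carry squalene numbers (O1, C2–C11 rings A and B, C12–C13 linker, C14–C19 ring C, C20–C23 side chain); ketone 32 is carried as a mixture of C15 epimers because that centre becomes trigonal in 34.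

Remark: C11 is S in 6–25 and R from 26 on without any change in space, because the CIP ranking of its substituents changes.

## Steps

Step 1
Reactants: 1 3-methylbut-3-enoic acid; 2 (R)-4-benzyloxazolidin-2-one
Product: 4 (R)-4-benzyl-3-(3-methylbut-3-enoyl)oxazolidin-2-one, via mixed pivalic anhydride 3 (not isolated)
Conditions: PivCl, Et3N, THF, −20 °C; then 2, LiCl, −20 → 0 °C
Reagents that add atoms: none
Why: Mixed-anhydride N-acylation of the oxazolidinone; the low temperature and absence of a strong base should keep the β,γ-alkene from moving into conjugation.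

Step 2
Reactants: 4 (R)-4-benzyl-3-(3-methylbut-3-enoyl)oxazolidin-2-one
Product: 6 (R)-4-benzyl-3-[(S)-2-(benzyloxymethyl)-3-methylbut-3-enoyl]oxazolidin-2-one, via titanium Z-enolate 5 (not isolated)
Conditions: TiCl4, i-Pr2NEt, CH2Cl2, 0 °C; then BnOCH2Cl, 0 °C
Reagents that add atoms: benzyl chloromethyl ether, ClCOCc1ccccc1
Why: Evans alkylation of the chelated Z enolate; the electrophile attacks the α-carbon C11 of the dienolate on the face away from the auxiliary benzyl group, which sets C11 as S.

Step 3
Reactants: 6 (R)-4-benzyl-3-[(S)-2-(benzyloxymethyl)-3-methylbut-3-enoyl]oxazolidin-2-one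
Product: 7 (S)-2-(benzyloxymethyl)-N-methoxy-N,3-dimethylbut-3-enamide
Conditions: MeNH(OMe)·HCl, AlMe3, CH2Cl2, 0 °C → rt
Reagents that add atoms: N,O-dimethylhydroxylamine hydrochloride, Cl.CNOC
Why: Aluminium amide aminolysis of the exocyclic imide carbonyl (Weinreb amide formation) is not basic enough to enolize C11 and releases the auxiliary for reuse.

Step 4
Reactants: 7 (S)-2-(benzyloxymethyl)-N-methoxy-N,3-dimethylbut-3-enamide; 8 (4-bromobut-1-yn-1-yl)trimethylsilane
Product: 10 (S)-3-(benzyloxymethyl)-2-methyl-8-(trimethylsilyl)oct-1-en-7-yn-4-one, via butynyl Grignard reagent 9 (not isolated)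
Conditions: 8, Mg, THF, 40 °C; then 7, THF, 0 °C; cold aq. NH4Cl
Reagents that add atoms: none
Why: Weinreb ketone synthesis; the chelated tetrahedral adduct stops at the ketone, and a cold buffered quench should avoid enolization of the β,γ-unsaturated ketone at C11.

Step 5
Reactants: 10 (S)-3-(benzyloxymethyl)-2-methyl-8-(trimethylsilyl)oct-1-en-7-yn-4-one
Product: 11 2-[(S)-1-(benzyloxy)-3-methylbut-3-en-2-yl]-2-[4-(trimethylsilyl)but-3-yn-1-yl]-1,3-dioxolane
Conditions: (TMSOCH2)2, TMSOTf (cat.), CH2Cl2, −78 → −20 °C; pyridine quench
Reagents that add atoms: 1,2-bis(trimethylsilyloxy)ethane, C[Si](C)(C)OCCO[Si](C)(C)C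
Why: TMSOTf-catalysed ketalization with the bis-silyl ether runs cold and without protic acid, the conditions least likely to enolize C11, shift the alkene or eliminate the β-benzyloxy group.

Step 6
Reactants: 11 2-[(S)-1-(benzyloxy)-3-methylbut-3-en-2-yl]-2-[4-(trimethylsilyl)but-3-yn-1-yl]-1,3-dioxolane
Product: 12 2-[(S)-1-(benzyloxy)-3-methylbut-3-en-2-yl]-2-(but-3-yn-1-yl)-1,3-dioxolane
Conditions: K2CO3 (cat.), MeOH, rt
Reagents that add atoms: none
Why: Methanolysis of the alkynyl C–Si bond; ketal, benzyl ether and alkene are inert.

Step 7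
Reactants: 13 methyl 2-hydroxy-2-methylpropanoate
Product: 14 2-hydroxy-N-methoxy-N,2-dimethylpropanamide
Conditions: MeNH(OMe)·HCl, i-PrMgCl, THF, −20 → 0 °C
Reagents that add atoms: N,O-dimethylhydroxylamine hydrochloride, Cl.CNOC
Why: Weinreb amide formation from the ester by the magnesium amide; the tertiary hydroxyl is carried as its alkoxide and returns on work-up.

Step 8
Reactants: 12 2-[(S)-1-(benzyloxy)-3-methylbut-3-en-2-yl]-2-(but-3-yn-1-yl)-1,3-dioxolane; 14 2-hydroxy-N-methoxy-N,2-dimethylpropanamide
Product: 17 7-{2-[(S)-1-(benzyloxy)-3-methylbut-3-en-2-yl]-1,3-dioxolan-2-yl}-2-hydroxy-2-methylhept-4-yn-3-one, via lithium acetylide 15 (not isolated), via chloromagnesium alkoxide 16 (not isolated)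
Conditions: 12, n-BuLi, THF, −78 °C; 14, i-PrMgCl, THF, −20 °C (second flask); combine, −78 → 0 °C; aq. NH4Cl
Reagents that add atoms: none
Why: Acylation of the acetylide by the Weinreb amide gives the ynone without over-addition; the hydroxyl is masked as its alkoxide so the acetylide is not quenched.

Step 9
Reactants: 17 7-{2-[(S)-1-(benzyloxy)-3-methylbut-3-en-2-yl]-1,3-dioxolan-2-yl}-2-hydroxy-2-methylhept-4-yn-3-one
Product: 18 5-(2-{2-[(S)-1-(benzyloxy)-3-methylbut-3-en-2-yl]-1,3-dioxolan-2-yl}ethyl)-2,2-dimethylfuran-3(2H)-one
Conditions: Et2NH, EtOH, rt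
Reagents that add atoms: none
Why: Conjugate addition of the amine to the ynone and addition–elimination by the tertiary hydroxyl is the standard closure to 2,2-dimethylfuran-3(2H)-ones; the amine is released again.

Step 10
Reactants: 18 5-(2-{2-[(S)-1-(benzyloxy)-3-methylbut-3-en-2-yl]-1,3-dioxolan-2-yl}ethyl)-2,2-dimethylfuran-3(2H)-one
Product: 19 cis-fused furanone–cyclobutane–cyclohexane photoadduct (4S,6R,7S,11S)
Conditions: hν (350 nm, Pyrex), degassed MeCN, 0.005 M, 0 °C
Reagents that add atoms: none
Why: Excitation of the furanone and intersystem crossing give the triplet vinylogous ester, whose C7 adds to C6 of the tethered alkene (6-exo-trig, closing ring B) to give a 1,4-diradical at C4 and C5; after spin inversion this collapses to the C4–C5 bond and closes the cyclobutane by radical recombination. The closest known reaction type is the intramolecular enone–alkene [2+2] photocycloaddition of furan-3(2H)-ones and other vinylogous esters that carry the alkene on a four-atom tether. Straight rather than crossed addition is needed, and is expected because the tether reaches C6 through an unstrained six-membered transition state and this is also the head-to-tail orientation preferred by a 1,1-disubstituted alkene. C7 and C4 follow from geometry: furanone and cyclobutane can only be cis-fused, and C4 and C5 must lie on the same face of ring B for the diradical to close. C6 is set relative to C11 by the fold of the tether: in the chair with the exocyclic methylene and the C11 benzyloxymethyl group both equatorial, the C7–C4 bond is axial and C7 reaches the alkene face that places the C6 methyl cis to C12, while an axial C12 in this chair would clash syn-axially with C4. Facial selectivity is therefore the selectivity the step needs, and the S centre at C11, held against epimerization by the flanking ketal, is the only element that secures it; the competing chair with the methylene axial would give the opposite C6/C7 pair and is weighed at the end. Chemoselectivity rests on the chromophores: only the furanone absorbs near 350 nm, it cannot enolize, the ketal removes the β,γ-unsaturated ketone, and high dilution suppresses dimerization.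

Step 11
Reactants: 19 cis-fused furanone–cyclobutane–cyclohexane photoadduct (4S,6R,7S,11S)
Product: 21 trans-fused oxepan-3-one (6R,7R,11S), via samarium enolate 20 (not isolated)
Conditions: SmI2 (2.5 equiv), HMPA, THF, −78 → 0 °C; aq. NH4Cl
Reagents that add atoms: none
Why: Proposed new method: electron transfer from SmI2 gives the C3 ketyl, and the adjacent cyclobutane bond C4–C7 should break because this releases the ring strain and leaves a tertiary radical at C7 stabilized by O1, whereas breaking C4–C5 would leave a primary radical and loss of O1 from C2 would release no strain; the C7 radical should then take up hydrogen on the face anti to the C6 methyl group (trans fusion), and the trivalent samarium enolate shields the new ketone until work-up; the closest known reaction type is the SmI2-promoted ketyl ring opening of cyclobutyl ketones made by [2+2] photocycloaddition, where a radical-stabilizing group on the distal carbon directs cleavage to the ring-fusion bond.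

Step 12
Reactants: 21 trans-fused oxepan-3-one (6R,7R,11S)
Product: 22 trans-fused oxepan-3-ol (3R,6R,7R,11S)
Conditions: (S)-2-methyl-CBS-oxazaborolidine, BH3·SMe2, THF, −20 °C
Reagents that add atoms: none
Why: CBS reduction; the catalyst distinguishes the quaternary C2 flank (large) from the C4 methylene (small), so the (S)-catalyst should give the 3R carbinol by reagent control.

Step 13
Reactants: 22 trans-fused oxepan-3-ol (3R,6R,7R,11S)
Product: 23 C3 tert-butyldimethylsilyl ether of 22
Conditions: TBSOTf, 2,6-lutidine, CH2Cl2, −78 → 0 °C
Reagents that add atoms: tert-butyldimethylsilyl triflate, CC(C)(C)[Si](C)(C)OS(=O)(=O)C(F)(F)F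
Why: The neopentyl-type carbinol needs the silyl triflate; with a hindered base at low temperature the dioxolane should survive.

Step 14
Reactants: 23 C3 tert-butyldimethylsilyl ether of 22
Product: 24 C12 primary alcohol (3R,6R,7R,11S)
Conditions: H2 (1 atm), 10% Pd/C, EtOAc, rt
Reagents that add atoms: none
Why: Hydrogenolysis of the benzyl ether; no alkene is present at this stage, and silyl ether and ketal are stable.

Step 15
Reactants: 24 C12 primary alcohol (3R,6R,7R,11S)
Product: 25 C12 aldehyde (3R,6R,7R,11S)
Conditions: Dess–Martin periodinane, NaHCO3, CH2Cl2, 0 °C → rt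
Reagents that add atoms: none
Why: Buffered Dess–Martin oxidation gives the α-branched aldehyde under neutral conditions that should not epimerize C11.

Step 16
Reactants: 25 C12 aldehyde (3R,6R,7R,11S)
Product: 26 C11 vinyl compound (3R,6R,7R,11R)
Conditions: Ph3PCH3Br, KN(SiMe3)2, THF, 0 °C; then 25, −78 → 0 °C
Reagents that add atoms: methyltriphenylphosphonium bromide, C[P+](c1ccccc1)(c1ccccc1)c1ccccc1.[Br-]
Why: Wittig methylenation; the unstabilized ylide adds at low temperature faster than it deprotonates C11, and C10 is still a ketal so no β,γ-unsaturated ketone can arise.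

Step 17
Reactants: 27 2-methylcyclohexane-1,3-dione
Product: 28 2-allyl-2-methylcyclohexane-1,3-dione
Conditions: allyl acetate, Pd(PPh3)4 (2 mol %), Et3N, THF, 50 °C
Reagents that add atoms: allyl acetate, C=CCOC(C)=O
Why: Tsuji–Trost C-allylation through a π-allyl complex of divalent palladium formed from the zerovalent catalyst; any O-allyl isomer re-ionizes and funnels to the C-allyl product.

Step 18
Reactants: 28 2-allyl-2-methylcyclohexane-1,3-dione
Product: 29 (2R,3R)-2-allyl-3-hydroxy-2-methylcyclohexan-1-one
Conditions: (S)-2-methyl-CBS-oxazaborolidine (20 mol %), catecholborane, toluene, −78 °C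
Reagents that add atoms: none
Why: CBS reduction used as a desymmetrization; the catalyst selects one enantiotopic carbonyl (3R carbinol, quaternary flank as the large group) and hydride enters anti to the larger allyl group, so OH ends cis to allyl (2R).

Step 19
Reactants: 29 (2R,3R)-2-allyl-3-hydroxy-2-methylcyclohexan-1-one
Product: 30 (2R,3R)-2-allyl-3-(tert-butyldimethylsilyloxy)-2-methylcyclohexan-1-one
Conditions: TBSCl, imidazole, DMF, 40 °C
Reagents that add atoms: tert-butyldimethylsilyl chloride, CC(C)(C)[Si](C)(C)Cl
Why: Standard silylation of a secondary alcohol; the β-silyloxy ketone cannot eliminate because the intervening carbon is quaternary.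

Step 20
Reactants: 30 (2R,3R)-2-allyl-3-(tert-butyldimethylsilyloxy)-2-methylcyclohexan-1-one
Product: 32 (2R,3R)-2-allyl-3-(tert-butyldimethylsilyloxy)-2,6-dimethylcyclohexan-1-one (C6 epimers), via lithium enolate 31 (not isolated)
Conditions: LiN(i-Pr)2, THF, −78 °C; then MeI, −78 → −20 °C
Reagents that add atoms: iodomethane, CI
Why: Enolate alkylation; only one α-position bears hydrogen, and the configuration of the new centre is irrelevant.

Step 21
Reactants: 32 (2R,3R)-2-allyl-3-(tert-butyldimethylsilyloxy)-2,6-dimethylcyclohexan-1-one (C6 epimers)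
Product: 34 (5R,6R)-6-allyl-5-(tert-butyldimethylsilyloxy)-2,6-dimethylcyclohex-1-en-1-yl triflate, via potassium enolate 33 (not isolated)
Conditions: KN(SiMe3)2, THF, −78 °C; then PhNTf2, −78 → 0 °C
Reagents that add atoms: N-phenylbis(trifluoromethanesulfonimide), O=S(=O)(N(c1ccccc1)S(=O)(=O)C(F)(F)F)C(F)(F)F
Why: The only remaining α-hydrogen gives the tetrasubstituted enolate, and O-sulfonylation delivers the enol triflate regiospecifically.

Step 22
Reactants: 26 C11 vinyl compound (3R,6R,7R,11R); 34 (5R,6R)-6-allyl-5-(tert-butyldimethylsilyloxy)-2,6-dimethylcyclohex-1-en-1-yl triflate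
Product: 36 coupled ketal (3R,6R,7R,11R,18R,19S), via B-alkyl-9-BBN borane 35 (not isolated)
Conditions: 26 (1.2 equiv), 9-BBN (1.1 equiv), THF, rt → 40 °C; then 34, Pd(dppf)Cl2 (10 mol %), AsPh3, Cs2CO3, DMF/H2O, 50 °C
Reagents that add atoms: none
Why: Anti-Markovnikov hydroboration of the monosubstituted alkene, then B-alkyl Suzuki–Miyaura coupling with the enol triflate forms C13–C14; all B–H is consumed before the allyl-bearing triflate is added, and the dppf/AsPh3 system is chosen to outrun β-hydride elimination.

Step 23
Reactants: 36 coupled ketal (3R,6R,7R,11R,18R,19S)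
Product: 37 C10 ketone (3R,6R,7R,11R,18R,19S)
Conditions: PPTS, acetone/H2O, 60 °C
Reagents that add atoms: water, O
Why: Mild acid hydrolysis of the ketal leaves the hindered secondary silyl ethers; C11 already carries its chain equatorially, the more stable arrangement next to the new carbonyl.

Step 24
Reactants: 37 C10 ketone (3R,6R,7R,11R,18R,19S)
Product: 38 C10 tertiary carbinol (3R,6R,7R,10S,11R,18R,19S)
Conditions: MeMgBr, CeCl3, THF, −78 → 0 °C
Reagents that add atoms: methylmagnesium bromide, C[Mg]Br
Why: Organocerium addition suppresses enolization toward C11; the axial path is blocked by the syn-axial C6 methyl group, so the methyl enters equatorially and the hydroxyl ends axial (10S).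

Step 25
Reactants: 38 C10 tertiary carbinol (3R,6R,7R,10S,11R,18R,19S)
Product: 39 bis-silyl ether of the target
Conditions: 2-methylbut-3-en-2-ol (excess), second-generation Hoveyda–Grubbs catalyst RuCl2(SIMes)(=CH-C6H4-2-O-i-Pr) (5 mol %), CH2Cl2, 40 °C
Reagents that add atoms: 2-methylbut-3-en-2-ol, CC(C)(O)C=C
Why: Cross-metathesis of the terminal allyl group with an excess of the slowly homodimerizing tertiary allylic alcohol should give the E alkene; the tetrasubstituted ring alkene is inert to the catalyst.

Step 26
Reactants: 39 bis-silyl ether of the target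
Product: 40 target
Conditions: TBAF, THF, 50 °C
Reagents that add atoms: none
Why: Fluoride cleavage of the two secondary silyl ethers; the basic medium spares the tertiary allylic alcohol, which an acidic deprotection could ionize.

## Compound list

1 | 3-methylbut-3-enoic acid | C=C(C)CC(=O)O | starting material
2 | (R)-4-benzyloxazolidin-2-one | O=C1N[C@H](Cc2ccccc2)CO1 | starting material
3 | 3-methylbut-3-enoic pivalic anhydride (formed in situ) | C=C(C)CC(=O)OC(=O)C(C)(C)C | intermediate
4 | (R)-4-benzyl-3-(3-methylbut-3-enoyl)oxazolidin-2-one | C=C(C)CC(=O)N1C(=O)OC[C@H]1Cc1ccccc1 | intermediate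
5 | trichlorotitanium Z-enolate of 4 (formed in situ) | C=C(C)/C=C(\O[Ti](Cl)(Cl)Cl)N1C(=O)OC[C@H]1Cc1ccccc1 | intermediate
6 | (R)-4-benzyl-3-[(S)-2-(benzyloxymethyl)-3-methylbut-3-enoyl]oxazolidin-2-one | C=C(C)[C@@H](COCc1ccccc1)C(=O)N1C(=O)OC[C@H]1Cc1ccccc1 | intermediate
7 | (S)-2-(benzyloxymethyl)-N-methoxy-N,3-dimethylbut-3-enamide | C=C(C)[C@@H](COCc1ccccc1)C(=O)N(C)OC | intermediate
8 | (4-bromobut-1-yn-1-yl)trimethylsilane | C[Si](C)(C)C#CCCBr | starting material
9 | [4-(trimethylsilyl)but-3-yn-1-yl]magnesium bromide (formed in situ) | C[Si](C)(C)C#CCC[Mg]Br | intermediate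
10 | (S)-3-(benzyloxymethyl)-2-methyl-8-(trimethylsilyl)oct-1-en-7-yn-4-one | C=C(C)[C@@H](COCc1ccccc1)C(=O)CCC#C[Si](C)(C)C | intermediate
11 | 2-[(S)-1-(benzyloxy)-3-methylbut-3-en-2-yl]-2-[4-(trimethylsilyl)but-3-yn-1-yl]-1,3-dioxolane | C=C(C)[C@@H](COCc1ccccc1)C1(CCC#C[Si](C)(C)C)OCCO1 | intermediate
12 | 2-[(S)-1-(benzyloxy)-3-methylbut-3-en-2-yl]-2-(but-3-yn-1-yl)-1,3-dioxolane | C=C(C)[C@@H](COCc1ccccc1)C1(CCC#C)OCCO1 | intermediate
13 | methyl 2-hydroxy-2-methylpropanoate | COC(=O)C(C)(C)O | starting material
14 | 2-hydroxy-N-methoxy-N,2-dimethylpropanamide | CON(C)C(=O)C(C)(C)O | intermediate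
15 | lithium acetylide of 12 (formed in situ) | C=C(C)[C@@H](COCc1ccccc1)C1(CCC#C[Li])OCCO1 | intermediate
16 | chloromagnesium alkoxide of 14 (formed in situ) | CON(C)C(=O)C(C)(C)O[Mg]Cl | intermediate
17 | 7-{2-[(S)-1-(benzyloxy)-3-methylbut-3-en-2-yl]-1,3-dioxolan-2-yl}-2-hydroxy-2-methylhept-4-yn-3-one | CC(C)(O)C(=O)C#CCCC1(OCCO1)[C@H](COCc1ccccc1)C(C)=C | intermediate
18 | 5-(2-{2-[(S)-1-(benzyloxy)-3-methylbut-3-en-2-yl]-1,3-dioxolan-2-yl}ethyl)-2,2-dimethylfuran-3(2H)-one (photosubstrate) | CC1(C)OC(=CC1=O)CCC1(OCCO1)[C@H](COCc1ccccc1)C(C)=C | intermediate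
19 | photoadduct (4S,6R,7S,11S): 2,2-dimethyldihydrofuran-3-one fused at C4–C7 to a cyclobutane (C4, C5, C6, C7) fused at C6–C7 to ring B; C6 methyl, C10 spiro-dioxolane, C11 benzyloxymethyl | CC1(C)O[C@]23CCC4(OCCO4)[C@H](COCc5ccccc5)[C@@]2(C)C[C@@H]3C1=O | intermediate
20 | diiodosamarium enolate of 21 (C3=C4, formed in situ) | CC1(C)O[C@@H]2CCC3(OCCO3)[C@H](COCc4ccccc4)[C@@]2(C)CC=C1O[Sm](I)I | intermediate
21 | trans-fused ring A/B oxepan-3-one (6R,7R,11S); 2,2,6-trimethyl, C10 dioxolane, C11 benzyloxymethyl | CC1(C)O[C@@H]2CCC3(OCCO3)[C@H](COCc4ccccc4)[C@@]2(C)CCC1=O | intermediate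
22 | C3 carbinol (3R,6R,7R,11S) of 21 | CC1(C)O[C@@H]2CCC3(OCCO3)[C@H](COCc4ccccc4)[C@@]2(C)CC[C@H]1O | intermediate
23 | C3 tert-butyldimethylsilyl ether of 22 | CC1(C)O[C@@H]2CCC3(OCCO3)[C@H](COCc4ccccc4)[C@@]2(C)CC[C@H]1O[Si](C)(C)C(C)(C)C | intermediate
24 | C12 primary alcohol (3R,6R,7R,11S); C3 silyl ether, C10 dioxolane | CC1(C)O[C@@H]2CCC3(OCCO3)[C@H](CO)[C@@]2(C)CC[C@H]1O[Si](C)(C)C(C)(C)C | intermediate
25 | C12 aldehyde (3R,6R,7R,11S) | CC1(C)O[C@@H]2CCC3(OCCO3)[C@H](C=O)[C@@]2(C)CC[C@H]1O[Si](C)(C)C(C)(C)C | intermediate
26 | C11 vinyl compound (3R,6R,7R,11R) | CC1(C)O[C@@H]2CCC3(OCCO3)[C@H](C=C)[C@@]2(C)CC[C@H]1O[Si](C)(C)C(C)(C)C | intermediate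
27 | 2-methylcyclohexane-1,3-dione | CC1C(=O)CCCC1=O | starting material
28 | 2-allyl-2-methylcyclohexane-1,3-dione | C=CCC1(C)C(=O)CCCC1=O | intermediate
29 | (2R,3R)-2-allyl-3-hydroxy-2-methylcyclohexan-1-one | C=CC[C@@]1(C)C(=O)CCC[C@H]1O | intermediate
30 | (2R,3R)-2-allyl-3-(tert-butyldimethylsilyloxy)-2-methylcyclohexan-1-one | C=CC[C@@]1(C)C(=O)CCC[C@H]1O[Si](C)(C)C(C)(C)C | intermediate
31 | lithium enolate of 30 (formed in situ) | C=CC[C@@]1(C)C(O[Li])=CCC[C@H]1O[Si](C)(C)C(C)(C)C | intermediate
32 | (2R,3R)-2-allyl-3-(tert-butyldimethylsilyloxy)-2,6-dimethylcyclohexan-1-one (C6 epimers) | C=CC[C@@]1(C)C(=O)C(C)CC[C@H]1O[Si](C)(C)C(C)(C)C | intermediate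
33 | potassium enolate of 32 (formed in situ) | C=CC[C@@]1(C)C(O[K])=C(C)CC[C@H]1O[Si](C)(C)C(C)(C)C | intermediate
34 | (5R,6R)-6-allyl-5-(tert-butyldimethylsilyloxy)-2,6-dimethylcyclohex-1-en-1-yl trifluoromethanesulfonate | C=CC[C@@]1(C)C(OS(=O)(=O)C(F)(F)F)=C(C)CC[C@H]1O[Si](C)(C)C(C)(C)C | intermediate
35 | B-alkyl-9-BBN borane from 26 (boron on C13, formed in situ) | CC1(C)O[C@@H]2CCC3(OCCO3)[C@H](CCB4C5CCCC4CCC5)[C@@]2(C)CC[C@H]1O[Si](C)(C)C(C)(C)C | intermediate
36 | coupled ketal (3R,6R,7R,11R,18R,19S); C10 dioxolane, C3 and C18 silyl ethers, C19 allyl | CC1(C)O[C@@H]2CCC3(OCCO3)[C@H](CCC4=C(C)CC[C@@H](O[Si](C)(C)C(C)(C)C)[C@@]4(C)CC=C)[C@@]2(C)CC[C@H]1O[Si](C)(C)C(C)(C)C | intermediate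
37 | C10 ketone (3R,6R,7R,11R,18R,19S) | CC1(C)O[C@@H]2CCC(=O)[C@H](CCC3=C(C)CC[C@@H](O[Si](C)(C)C(C)(C)C)[C@@]3(C)CC=C)[C@@]2(C)CC[C@H]1O[Si](C)(C)C(C)(C)C | intermediate
38 | C10 tertiary carbinol (3R,6R,7R,10S,11R,18R,19S); C19 allyl | CC1(C)O[C@@H]2CC[C@](C)(O)[C@H](CCC3=C(C)CC[C@@H](O[Si](C)(C)C(C)(C)C)[C@@]3(C)CC=C)[C@@]2(C)CC[C@H]1O[Si](C)(C)C(C)(C)C | intermediate
39 | 3,18-bis(tert-butyldimethylsilyl) ether of the target | CC1(C)O[C@@H]2CC[C@](C)(O)[C@H](CCC3=C(C)CC[C@@H](O[Si](C)(C)C(C)(C)C)[C@@]3(C)C/C=C/C(C)(C)O)[C@@]2(C)CC[C@H]1O[Si](C)(C)C(C)(C)C | intermediate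
40 | target | CC1=C(CC[C@@H]2[C@@]3(C)CC[C@@H](O)C(C)(C)O[C@@H]3CC[C@]2(C)O)[C@](C)(C/C=C/C(C)(C)O)[C@H](O)CC1 | target

## Step count and least certain steps

Total step count: 26. Longest linear sequence: 20 steps (steps 1–6, 8–16 and 22–26, from 1). Side branches: step 7 (one step) and steps 17–21 (five steps).

Step 11 (SmI2 ring expansion). The most likely failure is fragmentation in the wrong direction, or none.
- The C4–C7 bond lies close to the plane of the five-membered ring and overlaps poorly with the ketyl.
- Cleavage of the better aligned C4–C5 bond, reductive loss of O1 from C2 (α-alkoxy ketone cleavage) or simple reduction to the carbinol may therefore compete.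
- Hydrogen delivery to C7 from the methyl face would give the cis-fused bicycle.

The fallback uses known radical chemistry; it sets out from 19 and returns at 21. NaBH4 reduces the C3 ketone to the photoadduct carbinol F1. NaH, CS2 and MeI convert it to the xanthate F2. Bu3SnH and AIBN, added slowly in hot benzene, generate the C3 carbon radical. This is a cyclobutylcarbinyl radical with no competing heterolysis; it should open by β-scission of C4–C7 and, after hydrogen transfer to C7, give the oxepene F3 (C3=C4). mCPBA gives the epoxide F4. LiAlH4 opens it at the less hindered C4 and gives 22 together with its C3 epimer F5. Dess–Martin oxidation of the mixture converges on 21.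

Step 10 (key step). The most likely failure is poor facial selectivity.
- The tether can also fold through a second chair in which the exocyclic methylene and O1 are axial and C12 is still equatorial.
- That fold avoids the near-eclipsing of the C6 methyl group with C10 (A(1,2) strain) that the productive chair must accept, and it delivers C7 to the other alkene face (C4, C6 and C7 inverted relative to C11).
- Allylic strain at a 1,1-disubstituted alkene is a weak control element, so an unfavourable partition between the folds, up to a reversal of the sense, cannot be excluded.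
- Lesser risks are 1,5-hydrogen transfer from the allylic C11–H to the excited C7, and dimerization.

The fallback keeps the cycloaddition but relays chirality from the mirror-image C11 centre and corrects C11 afterwards; it sets out from 1 and returns at 22. Steps 1–9 are run with (S)-4-benzyloxazolidin-2-one. They lead through the mirror-image imide F6, alkylation product F7, Weinreb amide F8, ketone F9, ketal F10, alkyne F11 and ynone F12 to the enantiomeric furanone F13. If the methylene-axial chair is the preferred fold, F13 should give the photoadduct F14, which has C4, C6 and C7 as in 19 and only C11 inverted. SmI2 cleavage (oxepanone F15) and CBS reduction (carbinol F16) follow as in steps 11 and 12. Hydrolysis of the ketal (PPTS, wet acetone) gives the hydroxy ketone F17, in which C11 is α to the C10 carbonyl and carries its chain axially. Mild base (DBU, toluene) should equilibrate it to the equatorial epimer F18. Ketalization as in step 5 then returns 22.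

Step 22 (B-alkyl Suzuki–Miyaura coupling). The most likely failure is slow oxidative addition and transmetalation at a tetrasubstituted triflate flanked by a quaternary carbon, with a borane next to the congested C11. β-Hydride elimination, protodeboronation or triflate hydrolysis may then win, and stray B–H would hydroborate the allyl group.

The fallback forms C13–C14 by carbonyl addition; it sets out from 26 and returns at 36. Hydroboration–oxidation of 26 (9-BBN; NaOH, H2O2) gives the primary alcohol F19. I2, PPh3 and imidazole give the iodide F20. Iodine–lithium exchange (t-BuLi, −78 °C) and transmetalation with CeCl3 give a nucleophile that adds to ketone 32 and forms the tertiary carbinol F21. Dehydration (SOCl2, pyridine) toward C15 should give the tetrasubstituted alkene 36.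

## Further compounds

F1 | step 11 | C3 carbinol of photoadduct 19 (C3 epimers) | CC1(C)O[C@]23CCC4(OCCO4)[C@H](COCc5ccccc5)[C@@]2(C)C[C@@H]3C1O
F2 | step 11 | S-methyl xanthate of F1 | CC1(C)O[C@]23CCC4(OCCO4)[C@H](COCc5ccccc5)[C@@]2(C)C[C@@H]3C1OC(=S)SC
F3 | step 11 | trans-fused oxepene (C3=C4; 6R,7R,11S) | CC1(C)O[C@@H]2CCC3(OCCO3)[C@H](COCc4ccccc4)[C@@]2(C)CC=C1
F4 | step 11 | C3/C4 epoxide of F3 (face isomers) | CC1(C)O[C@@H]2CCC3(OCCO3)[C@H](COCc4ccccc4)[C@@]2(C)CC5OC15
F5 | step 11 | C3 epimer of 22 (3S,6R,7R,11S) | CC1(C)O[C@@H]2CCC3(OCCO3)[C@H](COCc4ccccc4)[C@@]2(C)CC[C@@H]1O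
F6 | step 10 | (S)-4-benzyl-3-(3-methylbut-3-enoyl)oxazolidin-2-one | C=C(C)CC(=O)N1C(=O)OC[C@@H]1Cc1ccccc1
F7 | step 10 | (S)-4-benzyl-3-[(R)-2-(benzyloxymethyl)-3-methylbut-3-enoyl]oxazolidin-2-one | C=C(C)[C@H](COCc1ccccc1)C(=O)N1C(=O)OC[C@@H]1Cc1ccccc1
F8 | step 10 | (R)-2-(benzyloxymethyl)-N-methoxy-N,3-dimethylbut-3-enamide | C=C(C)[C@H](COCc1ccccc1)C(=O)N(C)OC
F9 | step 10 | (R)-3-(benzyloxymethyl)-2-methyl-8-(trimethylsilyl)oct-1-en-7-yn-4-one | C=C(C)[C@H](COCc1ccccc1)C(=O)CCC#C[Si](C)(C)C
F10 | step 10 | 2-[(R)-1-(benzyloxy)-3-methylbut-3-en-2-yl]-2-[4-(trimethylsilyl)but-3-yn-1-yl]-1,3-dioxolane | C=C(C)[C@H](COCc1ccccc1)C1(CCC#C[Si](C)(C)C)OCCO1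
F11 | step 10 | 2-[(R)-1-(benzyloxy)-3-methylbut-3-en-2-yl]-2-(but-3-yn-1-yl)-1,3-dioxolane | C=C(C)[C@H](COCc1ccccc1)C1(CCC#C)OCCO1
F12 | step 10 | enantiomer of ynone 17 | CC(C)(O)C(=O)C#CCCC1(OCCO1)[C@@H](COCc1ccccc1)C(C)=C
F13 | step 10 | enantiomer of furanone 18 | CC1(C)OC(=CC1=O)CCC1(OCCO1)[C@@H](COCc1ccccc1)C(C)=C
F14 | step 10 | C11 epimer of photoadduct 19 | CC1(C)O[C@]23CCC4(OCCO4)[C@@H](COCc5ccccc5)[C@@]2(C)C[C@@H]3C1=O
F15 | step 10 | C11 epimer of oxepanone 21 | CC1(C)O[C@@H]2CCC3(OCCO3)[C@@H](COCc4ccccc4)[C@@]2(C)CCC1=O
F16 | step 10 | C11 epimer of carbinol 22 | CC1(C)O[C@@H]2CCC3(OCCO3)[C@@H](COCc4ccccc4)[C@@]2(C)CC[C@H]1O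
F17 | step 10 | C10 ketone with axial C11 benzyloxymethyl (C11 epimer of F18) | CC1(C)O[C@@H]2CCC(=O)[C@@H](COCc3ccccc3)[C@@]2(C)CC[C@H]1O
F18 | step 10 | C10 ketone with equatorial C11 benzyloxymethyl (C11 as in 22) | CC1(C)O[C@@H]2CCC(=O)[C@H](COCc3ccccc3)[C@@]2(C)CC[C@H]1O
F19 | step 22 | C13 primary alcohol from 26 | CC1(C)O[C@@H]2CCC3(OCCO3)[C@H](CCO)[C@@]2(C)CC[C@H]1O[Si](C)(C)C(C)(C)C
F20 | step 22 | C13 primary iodide | CC1(C)O[C@@H]2CCC3(OCCO3)[C@H](CCI)[C@@]2(C)CC[C@H]1O[Si](C)(C)C(C)(C)C
F21 | step 22 | C14 tertiary carbinol from addition to 32 (C14 and C15 epimers) | CC1(C)O[C@@H]2CCC3(OCCO3)[C@H](CCC4(O)C(C)CC[C@@H](O[Si](C)(C)C(C)(C)C)[C@@]4(C)CC=C)[C@@]2(C)CC[C@H]1O[Si](C)(C)C(C)(C)C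
A1 | alternative 1 | (S)-4-hydroxy-2,4-dimethylcyclohex-2-en-1-one | CC1=C[C@@](C)(O)CCC1=O
A2 | alternative 1 | ring C alkylmagnesium bromide (C12–MgBr; C18 TBS ether, C23 TES ether) | CC1=C(CC[Mg]Br)[C@](C)(C/C=C/C(C)(C)O[Si](CC)(CC)CC)[C@H](O[Si](C)(C)C(C)(C)C)CC1
A3 | alternative 1 | 4-methyl-4-(trimethylsilyloxy)pent-1-en-3-one | C=CC(=O)C(C)(C)O[Si](C)(C)C
A4 | alternative 1 | ring B diketone carrying ring C on C11 and the ring A chain on C6 | CC1=C(CC[C@@H]2[C@@](C)(CCC(=O)C(C)(C)O[Si](C)(C)C)C(=O)CC[C@]2(C)O)[C@](C)(C/C=C/C(C)(C)O[Si](CC)(CC)CC)[C@H](O[Si](C)(C)C(C)(C)C)CC1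
A5 | alternative 2 | diepoxide β-keto ester (3R; 6R,7R) | COC(=O)CC(=O)CC[C@H]1O[C@]1(C)CC[C@H]1OC1(C)C
A6 | alternative 2 | trans-fused oxepane–cyclohexanone β-keto ester | COC(=O)[C@@H]1[C@@]2(C)CC[C@@H](O)C(C)(C)O[C@@H]2CCC1=O
A7 | alternative 3 | trans-decalone (C2 ketone, C6 methyl, C11 dioxolane) | O=C1CCC[C@]2(C)C3(OCCO3)CCC[C@@H]12
A8 | alternative 3 | trans-fused seven-membered lactone (C2 carbonyl, C11 ketal) | O=C1CCC[C@]2(C)C3(OCCO3)CCC[C@H]2O1
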